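## Analysis of the target

Caraganin C is a 2,3,4-trisubstituted chroman. Ring A is a benzene ring with a methoxy group at C7, the pyran ring (ring C) holds O1, C2, C3 and C4, and ring B (2,4-dimethoxyphenyl) sits on C2. C3 carries a 4-hydroxybenzyl group and C4 an (E)-4-hydroxystyryl group. C2, C3 and C4 are contiguous stereocentres, all R, with 2,3-trans and 3,4-trans relationships, so all three substituents can be equatorial on the half-chair and the target is the most stable diastereomer. Only one centre therefore has to be set absolutely, and that is C4, which bears no heteroatom and cannot epimerise. C3 can be corrected by equilibration while C2 is a carbonyl or lactol carbon, and C2 itself is a benzylic ether carbon that ionises readily. The C2–O1 bond, a benzylic aryl ether activated by ortho- and para-methoxy groups, is acid-labile. The electron-rich styryl double bond excludes hydrogenolysis and strong acid, and two free phenols stand beside three aryl methyl ethers, so the phenol protecting groups must leave under neutral conditions. The hard part is to form the C4–C4a bond enantioselectively at a benzylic and allylic carbon, and at the ring A carbon para to the methoxy group. The strategy rests on one feature: O1, C8a and C4a with the 7-methoxy group are the oxygen, C1 and C6 of 3-methoxyphenol (8), and C4, C3 and C2 are the β-, α- and carbonyl carbons of an α-benzyl enal when C2 is held at the aldehyde level, the styryl group making that enal a 2,4-dienal.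

## Retrosynthetic reasoning

**O–Si bonds of 13.** Caraganin C (14) is traced to its bis(tert-butyldimethylsilyl) ether 13. Aryl silyl ethers are chosen because fluoride removes them without acid, hydrogen or a demethylating Lewis acid, the three conditions the C2–O1 bond, the styrene and the methyl ethers would not survive. The forward step only has to cleave two O–Si bonds.

**C2–aryl bond.** In 13 the bond from C2 to ring B is cut, giving lactol 10 and 1,3-dimethoxybenzene (11). C2 is at the acetal oxidation level in 10, so it can be turned into an oxocarbenium ion, and ring B is an arene nucleophilic enough to attack it through its 4-position. Ring B is thereby kept out of the enantioselective step, and C2 needs no separate control because the all-equatorial product is the thermodynamic one. The forward reaction must arylate C2 without opening the ring for good.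

**C4–C4a and O1–C2 bonds.** Lactol 10 is opened at O1–C2 to hydroxy aldehyde 9, and 9 is cut at C4–C4a into 3-methoxyphenol (8) and dienal 7. This is the central disconnection. It removes the pyran ring and both carbon stereocentres in one operation and leaves two achiral, flat components. The cut is made here and not at C2–C3 or C3–C4 because C4–C4a joins a phenol ortho carbon to an enal β-carbon, the polarity of a conjugate Friedel–Crafts alkylation, and the hydroxyl and aldehyde then close by themselves. The forward reaction, run through the iminium ion of 7 with a chiral primary amine salt, must choose the β- over the δ-carbon, the ortho carbon para to methoxy over the carbon para to hydroxyl, and one face of the β-carbon.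

**C2=C3 bond of dienal 7.** The trisubstituted double bond of 7 is cut into cinnamaldehyde 3 and propanal 6, a crossed aldol condensation. Only 6 can form an enamine or enolate and only 3 is used in excess, so the cross product is defined, and the (2E) geometry is the stable one. The forward step must avoid strong aqueous base, which would strip the aryl silyl ethers, and must suppress self-condensation of 6.

**Feeding the two aldehydes.** Cinnamaldehyde 3 comes from silylated aldehyde 2 by a two-carbon olefination with a formyl-stabilised phosphorus ylide, and 2 from 4-hydroxybenzaldehyde (1). Propanal 6 comes from silyl ether 5 by partial hydride reduction, and 5 from methyl 3-(4-hydroxyphenyl)propanoate (4). Ester 4 is preferred to an arylpropanol because its phenol is the only hydroxyl, so silylation needs no selectivity.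

## Alternatives that were turned down

**Alternative 1:** Disconnection of O1–C8a and C4–C4a, with ring A brought in as an aryne.
- Forward key step: the sodium alkoxide of hydroxy enone A2 adds to the 3-chloroaryne released by fluoride from silyl triflate A3. The chlorine sends the oxygen to the distal aryne carbon, and the aryl anion formed next to chlorine closes 6-exo-trig on the enone β-carbon. The product is chroman A1, with C4 set by the two existing centres.
- For it: the regiochemistry on ring A is fixed by the chlorine and does not depend on the ortho/para balance of a phenol, on which the chosen route relies. C2 and C3 come from well-understood acyclic aldol chemistry, so the absolute configuration does not hang on a new catalytic step, and ring B is present from the start. On these three points it is the stronger plan.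
- Against it: the alkoxide of A2 is a vinylogous aldolate and can fragment by retro-aldol cleavage before it meets the aryne, and the aryl anion can be quenched by the acidic γ-hydrogen instead of cyclising. A1 is still far from the target. The chlorine must be removed reductively, the ketone reduced and dehydrated to the (E)-styrene beside an acid-labile benzylic ether, and the methoxymethyl ethers cleaved with acid, the condition C2–O1 and the styrene tolerate worst. A2 and A3 each need several steps.
- Comparison: safer in regio- and absolute stereocontrol, but about twice as long and ending in acid. The chosen route delivers the styryl group and the C2 oxidation level directly and deprotects with fluoride.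

**Alternative 2:** Disconnection of the C4–styryl bond and the C3–CH2 bond on a preformed ring; coumarin A5 already contains ring A, O1 and C2 to C4.
- Forward key step: copper-catalysed asymmetric 1,4-addition of styryl Grignard reagent A6 to A5 sets C4, and the magnesium enolate is alkylated by benzyl bromide A7 anti to the new group, giving trans lactone A4. No ring is formed, and reduction of A4 to lactol 10 would join the endgame used here.
- For it: ring A regiochemistry is no issue at all, which is stronger than the chosen route. The 3,4-trans relationship is set kinetically by a dependable enolate alkylation, and A5 is commercial.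
- Against it: asymmetric copper-catalysed Grignard additions to coumarins are established for alkyl groups, whereas an alkenyl Grignard reagent conjugated to an electron-rich arene is a new and sluggish partner. Coumarin is a poor acceptor, so 1,2-attack on the lactone and uncatalysed addition threaten the selectivity. The magnesium enolate of an aryl ester can also open to a ketene and a phenoxide before the bromide reacts. A6 must be made geometrically pure, A7 is an unstable bromide, and one more reduction is needed.
- Comparison: the uncertainty is of the same kind, an unprecedented enantioselective C–C bond formation at C4. The chosen route closes the ring in the same step, lands on the lactol level directly and builds its dienal from two cheap phenols by condensation chemistry.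

**Alternative 3:** Disconnection of O1–C2, C2–C3 and C4–C4a at once, an oxa-Povarov annulation of an O-aryl oxocarbenium ion with an alkene.
- Forward key step: 3-methoxyphenol (8), aldehyde A9 and diene A10 combine under a chiral Brønsted acid. The mixed O-aryl O-methyl acetal formed in the flask ionises, the alkene of A10 remote from its conjugated aryl group attacks C2, and the ortho carbon of ring A captures the allyl cation. This gives diacetate A8, from which mild methanolysis would release caraganin C.
- For it: by far the shortest route, with three ring bonds and three stereocentres formed in one operation from three simple components and ring B in place. On step economy it is clearly stronger than the chosen route.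
- Against it: the cation has no hydrogen-bond donor, so the chiral acid can act only as a counter-anion, and enantiocontrol of such an ion in a three-component reaction has no close model. Under acid, A9 and 8 tend to C-alkylation of the phenol and not to acetal formation. The stepwise cationic course leaves the diastereoselectivity at three centres and the site of allyl cation capture open, and the product is acid-labile at C2–O1 under the conditions that form it.
- Comparison: the chosen strategy is longer, but its new step has to deliver only one C–C bond and one stereocentre, C3 and C2 settle thermodynamically, and a way back through known reactions exists.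

Key step: step 6

Assumption: for this new substrate pair the face of 7 that a given cinchona amine exposes cannot be fixed in advance. The route is written for the pseudo-enantiomer that gives the 4R series. Lactol 10 is expected as a mixture of anomers, which is of no consequence.

## Route

Step 1
Reactants: 1 4-hydroxybenzaldehyde
Product: 2 4-(tert-butyldimethylsilyloxy)benzaldehyde
Conditions: TBSCl, imidazole, DMF, 0 °C to rt
Reagents that add atoms: tert-butyldimethylsilyl chloride (TBSCl), CC(C)(C)[Si](C)(C)Cl
Why: Standard silylation of a phenol with imidazole as base and nucleophilic catalyst; the aldehyde is untouched.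

Step 2
Reactants: 2 4-(tert-butyldimethylsilyloxy)benzaldehyde
Product: 3 (E)-3-[4-(tert-butyldimethylsilyloxy)phenyl]prop-2-enal
Conditions: Ph3P=CHCHO (1.1 equiv), toluene, 80 °C
Reagents that add atoms: (triphenylphosphoranylidene)acetaldehyde, O=CC=P(c1ccccc1)(c1ccccc1)c1ccccc1
Why: Wittig reaction of a formyl-stabilised ylide, which should give the (E)-enal by two-carbon homologation; only a small excess of ylide is used so that a second homologation stays minor, and the neutral conditions spare the aryl silyl ether.

Step 3
Reactants: 4 methyl 3-(4-hydroxyphenyl)propanoate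
Product: 5 methyl 3-[4-(tert-butyldimethylsilyloxy)phenyl]propanoate
Conditions: TBSCl, imidazole, DMF, rt
Reagents that add atoms: tert-butyldimethylsilyl chloride (TBSCl), CC(C)(C)[Si](C)(C)Cl
Why: Silylation of the only hydroxyl group of 4, so no selectivity between hydroxyls is needed.

Step 4
Reactants: 5 methyl 3-[4-(tert-butyldimethylsilyloxy)phenyl]propanoate
Product: 6 3-[4-(tert-butyldimethylsilyloxy)phenyl]propanal
Conditions: iBu2AlH (1.05 equiv), CH2Cl2, −78 °C; then MeOH, aq. potassium sodium tartrate
Reagents that add atoms: none
Why: Partial reduction of a methyl ester: at −78 °C the tetrahedral aluminium alkoxide persists and releases the aldehyde only on work-up; the aryl silyl ether is inert to the hydride.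

Step 5
Reactants: 3 (E)-3-[4-(tert-butyldimethylsilyloxy)phenyl]prop-2-enal; 6 3-[4-(tert-butyldimethylsilyloxy)phenyl]propanal
Product: 7 (2E,4E)-2-[4-(tert-butyldimethylsilyloxy)benzyl]-5-[4-(tert-butyldimethylsilyloxy)phenyl]penta-2,4-dienal
Conditions: pyrrolidine (20 mol%), PhCO2H (20 mol%), CH2Cl2, rt; 6 added slowly to 3 (1.5 equiv)
Reagents that add atoms: none
Why: Crossed aldol condensation under secondary-amine salt catalysis (Mannich-type addition of the enamine of 6 to the carbonyl carbon of the iminium ion of 3, then loss of the amine); 3 has no enolisable hydrogen, so only 6 can be the nucleophile, and slow addition of 6 to excess 3 should hold back its self-condensation. The (2E) geometry with the formyl group trans to the dienyl chain is the thermodynamic one, and the buffered amine leaves intact the aryl silyl ethers that hydroxide in alcohol would cleave.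

Step 6
Reactants: 7 (2E,4E)-2-[4-(tert-butyldimethylsilyloxy)benzyl]-5-[4-(tert-butyldimethylsilyloxy)phenyl]penta-2,4-dienal; 8 3-methoxyphenol
Product: 10 (3R,4R)-3-[4-(tert-butyldimethylsilyloxy)benzyl]-4-[(E)-4-(tert-butyldimethylsilyloxy)styryl]-7-methoxychroman-2-ol (3,4-trans lactol; anomeric mixture), via hydroxy aldehyde 9 (not isolated)
Conditions: 8 (3 equiv), 9-amino-9-deoxy-epi-quinidine or 9-amino-9-deoxy-epi-quinine (20 mol%; the one of the appropriate hand for 4R), CF3CO2H (30 mol%), toluene (0.5 M), 40 °C
Reagents that add atoms: none
Why: Proposed new method: the primary amine, unlike a secondary amine, condenses with the hindered α-branched aldehyde of 7 to a dienyl iminium ion, the carbon of 8 that is ortho to hydroxyl and para to methoxy adds to its β-carbon (C3 of 7) in a Friedel–Crafts alkylation that forms C4–C4a, and the resulting enamine is protonated at the α-carbon and hydrolysed to hydroxy aldehyde 9. The phenolic hydroxyl of 9 then closes on the aldehyde carbon by 6-exo-trig hemiacetalisation (O1–C2), which gives the pyran ring as lactol 10. The closest known reaction types are the secondary-amine-catalysed Friedel–Crafts alkylation and hemiacetalisation of naphthols and polyoxygenated phenols with β-substituted enals to chroman-2-ols and the cinchona primary-amine-catalysed conjugate addition of indoles to α-branched enals; an α-branched 2,4-dienal with a singly activated phenol has not been shown. C4 is controlled by the catalyst: the quinuclidine nitrogen, set free when its proton is used to form the iminium ion, hydrogen-bonds the phenolic hydroxyl and delivers the ortho carbon to one face of C3 of 7, the Re face being the one required for 4R. C3 is under thermodynamic control, since 10 stays in equilibrium with 9, whose α-carbon epimerises through its enamine with the catalyst until the 3,4-trans lactol with both groups equatorial prevails; the anomeric centre stays a mixture and is erased in step 7. β- over δ-attack is expected because the δ-carbon bears the aryl group, attack there would break the styrene conjugation, and only the β-adduct can close a six-membered ring. Ortho- over para-attack rests on the hydrogen-bonded delivery and on the para-methoxy activation of that ortho carbon, while the other ortho carbon lies between two substituents. The aryl silyl ethers should tolerate the buffered acid.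

Step 7
Reactants: 10 (3R,4R)-3-[4-(tert-butyldimethylsilyloxy)benzyl]-4-[(E)-4-(tert-butyldimethylsilyloxy)styryl]-7-methoxychroman-2-ol; 11 1,3-dimethoxybenzene
Product: 13 (2R,3R,4R)-3-[4-(tert-butyldimethylsilyloxy)benzyl]-4-[(E)-4-(tert-butyldimethylsilyloxy)styryl]-2-(2,4-dimethoxyphenyl)-7-methoxychroman, via oxocarbenium ion 12 (not isolated)
Conditions: 11 (10 equiv), BF3·OEt2 (1.2 equiv), 4 Å molecular sieves, CH2Cl2, −40 to −10 °C; then aq. NaHCO3
Reagents that add atoms: none
Why: Friedel–Crafts arylation of a lactol through its oxocarbenium ion: BF3 ionises either anomer of 10 to 12, which is attacked by C4 of 11 (para to one methoxy, ortho to the other), used in large excess so that ring A of a second molecule cannot compete. C2 is set under thermodynamic control, because attack anti to the C3 benzyl group and reversible ionisation of the doubly methoxy-activated benzylic C2–O1 bond both lead to the all-equatorial 2,3-trans-3,4-trans isomer. The aryl silyl ethers and methyl ethers should be inert to BF3 at low temperature, and the ring of the C3 benzyl group, whose free positions are meta to its silyloxy group, is too poor a nucleophile to close a five-membered ring onto C2.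

Step 8
Reactants: 13 (2R,3R,4R)-3-[4-(tert-butyldimethylsilyloxy)benzyl]-4-[(E)-4-(tert-butyldimethylsilyloxy)styryl]-2-(2,4-dimethoxyphenyl)-7-methoxychroman
Product: 14 caraganin C, (2R,3R,4R)-2-(2,4-dimethoxyphenyl)-3-(4-hydroxybenzyl)-4-[(E)-4-hydroxystyryl]-7-methoxychroman
Conditions: Bu4NF (2.5 equiv), AcOH (2.5 equiv), THF, 0 °C
Reagents that add atoms: none
Why: Fluoride-induced desilylation of both aryl silyl ethers, driven by Si–F bond formation; acetic acid buffers the phenoxides, so neither the acid-labile C2–O1 bond nor the hydroxystyryl unit meets harsh conditions, and no stereocentre is touched.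

## Compound list

1 | 4-hydroxybenzaldehyde | O=Cc1ccc(O)cc1 | starting material
2 | 4-(tert-butyldimethylsilyloxy)benzaldehyde | CC(C)(C)[Si](C)(C)Oc1ccc(C=O)cc1 | intermediate
3 | (E)-3-[4-(tert-butyldimethylsilyloxy)phenyl]prop-2-enal | CC(C)(C)[Si](C)(C)Oc1ccc(/C=C/C=O)cc1 | intermediate
4 | methyl 3-(4-hydroxyphenyl)propanoate | COC(=O)CCc1ccc(O)cc1 | starting material
5 | methyl 3-[4-(tert-butyldimethylsilyloxy)phenyl]propanoate | COC(=O)CCc1ccc(O[Si](C)(C)C(C)(C)C)cc1 | intermediate
6 | 3-[4-(tert-butyldimethylsilyloxy)phenyl]propanal | O=CCCc1ccc(O[Si](C)(C)C(C)(C)C)cc1 | intermediate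
7 | (2E,4E)-2-[4-(tert-butyldimethylsilyloxy)benzyl]-5-[4-(tert-butyldimethylsilyloxy)phenyl]penta-2,4-dienal | O=C/C(Cc1ccc(O[Si](C)(C)C(C)(C)C)cc1)=C/C=C/c1ccc(O[Si](C)(C)C(C)(C)C)cc1 | intermediate
8 | 3-methoxyphenol | COc1cccc(O)c1 | starting material
9 | (2R,3R,4E)-2-[4-(tert-butyldimethylsilyloxy)benzyl]-3-(2-hydroxy-4-methoxyphenyl)-5-[4-(tert-butyldimethylsilyloxy)phenyl]pent-4-enal (open form of 10; formed in the flask and not isolated) | O=C[C@H](Cc1ccc(O[Si](C)(C)C(C)(C)C)cc1)[C@H](c1ccc(OC)cc1O)/C=C/c1ccc(O[Si](C)(C)C(C)(C)C)cc1 | intermediate
10 | (3R,4R)-3-[4-(tert-butyldimethylsilyloxy)benzyl]-4-[(E)-4-(tert-butyldimethylsilyloxy)styryl]-7-methoxychroman-2-ol (anomeric mixture; the 2R anomer with equatorial hydroxyl is drawn) | COc1ccc2c(c1)O[C@@H](O)[C@H](Cc1ccc(O[Si](C)(C)C(C)(C)C)cc1)[C@H]2/C=C/c1ccc(O[Si](C)(C)C(C)(C)C)cc1 | intermediate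
11 | 1,3-dimethoxybenzene | COc1cccc(OC)c1 | starting material
12 | (3R,4R)-3-[4-(tert-butyldimethylsilyloxy)benzyl]-4-[(E)-4-(tert-butyldimethylsilyloxy)styryl]-7-methoxy-3,4-dihydrochromen-1-ium (cyclic oxocarbenium ion; formed in the flask and not isolated) | COc1ccc2c(c1)[O+]=C[C@H](Cc1ccc(O[Si](C)(C)C(C)(C)C)cc1)[C@H]2/C=C/c1ccc(O[Si](C)(C)C(C)(C)C)cc1 | intermediate
13 | (2R,3R,4R)-3-[4-(tert-butyldimethylsilyloxy)benzyl]-4-[(E)-4-(tert-butyldimethylsilyloxy)styryl]-2-(2,4-dimethoxyphenyl)-7-methoxychroman | COc1ccc2c(c1)O[C@@H](c1ccc(OC)cc1OC)[C@H](Cc1ccc(O[Si](C)(C)C(C)(C)C)cc1)[C@H]2/C=C/c1ccc(O[Si](C)(C)C(C)(C)C)cc1 | intermediate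
14 | caraganin C, (2R,3R,4R)-2-(2,4-dimethoxyphenyl)-3-(4-hydroxybenzyl)-4-[(E)-4-hydroxystyryl]-7-methoxychroman | COc1ccc2c(c1)O[C@@H](c1ccc(OC)cc1OC)[C@H](Cc1ccc(O)cc1)[C@H]2/C=C/c1ccc(O)cc1 | target

## Step count and least certain steps

Total: 8 steps. Longest linear sequence: 6 steps (1 → 2 → 3 → 7 → 10 → 13 → 14; the branch from 4 through 5 and 6 is equally long).

**Step 6 (key step).** Three things may go wrong.
- Conversion may stall: the α-benzyl group and the electron-releasing 4-silyloxyphenyl group both lower the electrophilicity of the dienyl iminium ion, 8 is only a moderate nucleophile, and the catalyst may rest as the unreactive dienimine.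
- Alkylation may occur through the carbon para to the hydroxyl, which cannot cyclise, or excess 8 may arylate the lactol further.
- Facial selectivity may be poor because several iminium geometries are populated.

The acid-to-amine ratio, a chiral phosphoric acid as counter-anion and a primary amine–thiourea are the first variables to change within the step. The fallback uses known chemistry and makes the C4–styryl bond in place of the C4–C4a bond. It sets out from 2 and returns at 10.
- 2 is converted by boron–Wittig olefination (bis(pinacolato)borylmethane, lithium 2,2,6,6-tetramethylpiperidide, THF, −78 °C to rt) into 2-[(E)-2-[4-(tert-butyldimethylsilyloxy)phenyl]ethenyl]-4,4,5,5-tetramethyl-1,3,2-dioxaborolane F1, whose pinacol group is cleaved (NaIO4, NH4OAc, acetone–water) to (E)-2-[4-(tert-butyldimethylsilyloxy)phenyl]ethenylboronic acid F2.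
- Commercial 2-hydroxy-4-methoxybenzaldehyde F3 is homologated with (triphenylphosphoranylidene)acetaldehyde to (E)-3-(2-hydroxy-4-methoxyphenyl)prop-2-enal F4.
- F2 and F4 are combined with (R)-α,α-diphenylprolinol trimethylsilyl ether (20 mol%) in toluene. This is the known amine-catalysed conjugate addition of alkenylboronic acids to 2-hydroxycinnamaldehydes, in which the ortho-hydroxyl binds boron and the alkenyl group is passed to the β-carbon of the iminium ion. By the usual shielding model this catalyst enantiomer leaves the Re face open (to be confirmed), and the product should be (4S)-4-[(E)-4-(tert-butyldimethylsilyloxy)styryl]-7-methoxychroman-2-ol F5.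
- Oxidation (TEMPO, PhI(OAc)2, CH2Cl2) gives (4S)-4-[(E)-4-(tert-butyldimethylsilyloxy)styryl]-7-methoxychroman-2-one F6.
- The alkylating agent is made from 2 by reduction (NaBH4, EtOH, 0 °C) to [4-(tert-butyldimethylsilyloxy)phenyl]methanol F7 and Appel bromination (CBr4, PPh3, CH2Cl2, 0 °C) to 4-(tert-butyldimethylsilyloxy)benzyl bromide F8 (identical with A7).
- The lithium enolate of F6 (LiN(SiMe3)2, THF, −78 °C) is alkylated by F8 anti to the C4 substituent, giving (3R,4R)-3-[4-(tert-butyldimethylsilyloxy)benzyl]-4-[(E)-4-(tert-butyldimethylsilyloxy)styryl]-7-methoxychroman-2-one F9 (identical with A4). iBu2AlH in CH2Cl2 at −78 °C reduces F9 to lactol 10.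

**Step 7.** Re-ionisation of the C2–O1 bond of 13 may let excess 11 capture the ring-opened benzylic cation (over-arylation with loss of the pyran ring). Ring A of a second molecule may attack 12 (oligomerisation), and the styrene may be protonated by the hydrated Lewis acid. The fallback separates C–C bond formation from ring closure; it sets out from 10 and returns at 13. 1-Bromo-2,4-dimethoxybenzene F10 is lithiated (n-BuLi, THF, −78 °C), and three equivalents of the aryllithium are added to 10, which reacts through its open aldehyde form. This gives (2R,3R,4E)-2-[4-(tert-butyldimethylsilyloxy)benzyl]-1-(2,4-dimethoxyphenyl)-3-(2-hydroxy-4-methoxyphenyl)-5-[4-(tert-butyldimethylsilyloxy)phenyl]pent-4-en-1-ol F11 as a mixture of carbinol epimers. A catalytic amount of p-toluenesulfonic acid in dilute CH2Cl2 at 0 °C ionises the doubly activated benzylic alcohol, and the phenolic hydroxyl closes the ring (SN1 cyclodehydration) to the 2,3-trans flavan 13, with no external nucleophile present.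

**Step 5.** Self-condensation of 6 may outrun the crossed reaction, because the carbonyl group of 3 is deactivated by its donor aryl group. The fallback is a directed aldol condensation with a preformed aza-enolate; it sets out from 6 and returns at 7. 6 is condensed with cyclohexylamine (MgSO4, Et2O, 0 °C) to (E)-N-cyclohexyl-3-[4-(tert-butyldimethylsilyloxy)phenyl]propan-1-imine F12. Deprotonation with LiN(iPr)2 (THF, −78 °C) and 1,2-addition to 3 give (4E)-2-[4-(tert-butyldimethylsilyloxy)benzyl]-1-(cyclohexylimino)-5-[4-(tert-butyldimethylsilyloxy)phenyl]pent-4-en-3-ol F13. Aqueous oxalic acid then hydrolyses the imine and dehydrates the allylic alcohol to 7.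

**Step 2.** A second homologation of 3 by the ylide and incomplete conversion of the electron-rich aldehyde may lower the yield and complicate purification. The fallback builds the enal by olefination and redox adjustment; it sets out from 2 and returns at 3. Horner–Wadsworth–Emmons reaction of 2 (triethyl phosphonoacetate, NaH, THF, 0 °C) gives ethyl (E)-3-[4-(tert-butyldimethylsilyloxy)phenyl]prop-2-enoate F14. Reduction (iBu2AlH, CH2Cl2, −78 °C) gives (E)-3-[4-(tert-butyldimethylsilyloxy)phenyl]prop-2-en-1-ol F15, and MnO2 in CH2Cl2 oxidises the allylic alcohol to 3.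

## Further compounds

F1 | step 6 | 2-[(E)-2-[4-(tert-butyldimethylsilyloxy)phenyl]ethenyl]-4,4,5,5-tetramethyl-1,3,2-dioxaborolane | CC(C)(C)[Si](C)(C)Oc1ccc(/C=C/B2OC(C)(C)C(C)(C)O2)cc1
F2 | step 6 | (E)-2-[4-(tert-butyldimethylsilyloxy)phenyl]ethenylboronic acid | CC(C)(C)[Si](C)(C)Oc1ccc(/C=C/B(O)O)cc1
F3 | step 6 | 2-hydroxy-4-methoxybenzaldehyde | COc1ccc(C=O)c(O)c1
F4 | step 6 | (E)-3-(2-hydroxy-4-methoxyphenyl)prop-2-enal | COc1ccc(/C=C/C=O)c(O)c1
F5 | step 6 | (4S)-4-[(E)-4-(tert-butyldimethylsilyloxy)styryl]-7-methoxychroman-2-ol (anomeric mixture) | COc1ccc2c(c1)OC(O)C[C@H]2/C=C/c1ccc(O[Si](C)(C)C(C)(C)C)cc1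
F6 | step 6 | (4S)-4-[(E)-4-(tert-butyldimethylsilyloxy)styryl]-7-methoxychroman-2-one | COc1ccc2c(c1)OC(=O)C[C@H]2/C=C/c1ccc(O[Si](C)(C)C(C)(C)C)cc1
F7 | step 6 | [4-(tert-butyldimethylsilyloxy)phenyl]methanol | CC(C)(C)[Si](C)(C)Oc1ccc(CO)cc1
F8 | step 6 | 4-(tert-butyldimethylsilyloxy)benzyl bromide | CC(C)(C)[Si](C)(C)Oc1ccc(CBr)cc1
F9 | step 6 | (3R,4R)-3-[4-(tert-butyldimethylsilyloxy)benzyl]-4-[(E)-4-(tert-butyldimethylsilyloxy)styryl]-7-methoxychroman-2-one | COc1ccc2c(c1)OC(=O)[C@H](Cc1ccc(O[Si](C)(C)C(C)(C)C)cc1)[C@H]2/C=C/c1ccc(O[Si](C)(C)C(C)(C)C)cc1
F10 | step 7 | 1-bromo-2,4-dimethoxybenzene | COc1ccc(Br)c(OC)c1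
F11 | step 7 | (2R,3R,4E)-2-[4-(tert-butyldimethylsilyloxy)benzyl]-1-(2,4-dimethoxyphenyl)-3-(2-hydroxy-4-methoxyphenyl)-5-[4-(tert-butyldimethylsilyloxy)phenyl]pent-4-en-1-ol (both carbinol epimers) | OC(c1ccc(OC)cc1OC)[C@H](Cc1ccc(O[Si](C)(C)C(C)(C)C)cc1)[C@H](c1ccc(OC)cc1O)/C=C/c1ccc(O[Si](C)(C)C(C)(C)C)cc1
F12 | step 5 | (E)-N-cyclohexyl-3-[4-(tert-butyldimethylsilyloxy)phenyl]propan-1-imine | CC(C)(C)[Si](C)(C)Oc1ccc(CC/C=N/C2CCCCC2)cc1
F13 | step 5 | (4E)-2-[4-(tert-butyldimethylsilyloxy)benzyl]-1-(cyclohexylimino)-5-[4-(tert-butyldimethylsilyloxy)phenyl]pent-4-en-3-ol (mixture of diastereomers) | CC(C)(C)[Si](C)(C)Oc1ccc(CC(/C=N/C2CCCCC2)C(O)/C=C/c2ccc(O[Si](C)(C)C(C)(C)C)cc2)cc1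
F14 | step 2 | ethyl (E)-3-[4-(tert-butyldimethylsilyloxy)phenyl]prop-2-enoate | CCOC(=O)/C=C/c1ccc(O[Si](C)(C)C(C)(C)C)cc1
F15 | step 2 | (E)-3-[4-(tert-butyldimethylsilyloxy)phenyl]prop-2-en-1-ol | OC/C=C/c1ccc(O[Si](C)(C)C(C)(C)C)cc1
A1 | alternative 1 | all-trans 5-chloro-2-(2,4-dimethoxyphenyl)-7-methoxy-3-[4-(methoxymethoxy)benzyl]-4-{2-[4-(methoxymethoxy)phenyl]-2-oxoethyl}chroman (enantiomer drawn) | COc1cc(Cl)c2c(c1)O[C@@H](c1ccc(OC)cc1OC)[C@H](Cc1ccc(OCOC)cc1)[C@H]2CC(=O)c1ccc(OCOC)cc1
A2 | alternative 1 | (E)-5-(2,4-dimethoxyphenyl)-5-hydroxy-4-[4-(methoxymethoxy)benzyl]-1-[4-(methoxymethoxy)phenyl]pent-2-en-1-one (4,5-anti; enantiomer drawn) | O[C@@H](c1ccc(OC)cc1OC)[C@H](Cc1ccc(OCOC)cc1)/C=C/C(=O)c1ccc(OCOC)cc1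
A3 | alternative 1 | 2-chloro-4-methoxy-6-(trimethylsilyl)phenyl trifluoromethanesulfonate | COc1cc(Cl)c(OS(=O)(=O)C(F)(F)F)c(c1)[Si](C)(C)C
A4 | alternative 2 | trans-3-[4-(tert-butyldimethylsilyloxy)benzyl]-4-[(E)-4-(tert-butyldimethylsilyloxy)styryl]-7-methoxychroman-2-one (enantiomer drawn) | COc1ccc2c(c1)OC(=O)[C@H](Cc1ccc(O[Si](C)(C)C(C)(C)C)cc1)[C@H]2/C=C/c1ccc(O[Si](C)(C)C(C)(C)C)cc1
A5 | alternative 2 | 7-methoxycoumarin | COc1ccc2ccc(=O)oc2c1
A6 | alternative 2 | (E)-2-[4-(tert-butyldimethylsilyloxy)phenyl]ethenylmagnesium bromide | CC(C)(C)[Si](C)(C)Oc1ccc(/C=C/[Mg]Br)cc1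
A7 | alternative 2 | 4-(tert-butyldimethylsilyloxy)benzyl bromide | CC(C)(C)[Si](C)(C)Oc1ccc(CBr)cc1
A8 | alternative 3 | caraganin C di-O-acetate | COc1ccc2c(c1)O[C@@H](c1ccc(OC)cc1OC)[C@H](Cc1ccc(OC(C)=O)cc1)[C@H]2/C=C/c1ccc(OC(C)=O)cc1
A9 | alternative 3 | 2,4-dimethoxybenzaldehyde | COc1ccc(C=O)c(OC)c1
A10 | alternative 3 | (1E,3E)-1,5-bis(4-acetoxyphenyl)penta-1,3-diene | CC(=O)Oc1ccc(C/C=C/C=C/c2ccc(OC(C)=O)cc2)cc1
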